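The rate constants belong to no real substance; the run is a simulation.

What is left of the substrate at the end has not become intermediate, so I counted that leftover first.

the same everywhere: catalyst 2.4 mM

|  | substrate | time | remark |
|---|---|---|---|
| ochre | 1.2 M (fed, over 24.0 min) | 30 min | a stirred flask in which substrate is dosed at a steady rate over 24.0 min without added volume, worked up at 30 min |
| grey | 1.2 M |  | one stirred flow tank at steady state, fed with the mixture as stated, mean residence time 30 min |
| green | 1.2 M | 30 min | a closed flask charged with all of it at once and left for 30 min |

    substrate → intermediate (k1 = 0.0011 s⁻¹)
    catalyst + intermediate → catalyst + product (k2 = 0.079 M⁻¹ s⁻¹)
    2 catalyst ⇌ resting dimer, settled at all times (K3 = 8900 M⁻¹)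

1. the set-up with the highest amount of intermediate at the outlet or at the end, in percent of the substrate put in ("none" if the first two lie within 2 percentage points) (ochre / grey / green / none)
2. amount of intermediate at the outlet or at the end, in percent of the substrate put in, ochre
3. amount of intermediate at the outlet or at the end, in percent of the substrate put in, grey
4. amount of intermediate at the outlet or at the end, in percent of the substrate put in, green

- for a step with 2 of a species take k times the square, and two of it per event
- the stated concentrations are those of everything mixed, before any reaction; amounts are the same in each set-up
- the feed brings no volume worth counting
- run time (ochre): 30 min

A portion of substrate lives 15.2 min on average, so the run of 30 min serves 1.98 lifetimes; I call this count, time in the vessel over substrate lifetime, the lifetimes served. In the green flask the leftover is exp(−served), which puts the upper bound on intermediate at 86.2 %. In the grey tank the leftover is 1/(1 + served), so its upper bound is 66.4 %. In the ochre flask the last portion is served 0.396 lifetimes and the first 1.98, and averaging the leftover over the dose gives an upper bound of 66.2 %.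

For the lower bound I took the catalyst balance, which counts the resting dimer (the resting state) twice. It leaves 0.340 mM free of the 2.4 mM charged, so intermediate lives 620 min. Intermediate formed at the first moment of the green flask keeps exp(−0.0484), which gives a lower bound of 82.1 %. That is higher than the upper bounds of ochre and grey, so I committed to green. In the green flask, intermediate forms on average 10.3 min into the run, and that tightened my figure to 83.5 %.

The forecast gave 65 % for ochre, 63.4 % for grey and 83.5 % for green, with green best, on the ground “Everything is then linear in series”. Its green figure lay inside my bracket, and its other two lay under their upper bounds.

The flasks gave 65.0 % for ochre, 63.4 % for grey and 83.5 % for green, with green best.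

The substrate lifetime of 15.2 min was far shorter than the intermediate lifetime of 620 min. With 1.98 lifetimes served, the green flask stood 2.7 percentage points under its upper bound, and the ochre flask 1.2 points under its own. When the ochre dose went in over 9.00 min, its last portion was served 1.39 lifetimes, the upper bound rose to 81.2 %, and the intermediate stood at 79.0 %.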